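**Retrosynthetic overview**
1. Target ⇐ C15 carboxylic acid (mixed-anhydride/NaBH4 reduction) ⇐ 6β-acetoxy-7-ene: a singlet-oxygen ene reaction installs 7α-OH and moves the olefin to C8=C9.
2. 6β-Acetoxy-7-ene ⇐ 7-en-6-one (α-face hydride, acetylation) ⇐ allylic oxidation at C6 of (13Z)-labda-7,13-dien-15-oic acid, whose 13Z olefin ⇐ syn-methylcupration of a bicyclic alk-2-ynoic acid.
3. Rings A and B ⇐ one enantioselective, proton-initiated chair–chair bicyclization of the whole acyclic C19 trienynoic acid: ring A closes first (C4–C5), ring B second (C9–C10); C5, C9 and C10 are set together.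
4. Acyclic acid ⇐ (2E,6E)-farnesyl bromide + but-2-ynoic acid (γ-alkylation of the dianion).

Assumption: labdane numbering and α/β notation are used (H-5 α and the C10 methyl β, i.e. the 5S,10S series read from the target SMILES), and (2E,6E)-farnesyl bromide is taken as a purchasable starting material.

**Step 1**
Reactants: 1 (2E,6E)-farnesyl bromide; 2 but-2-ynoic acid
Product: 4 (6E,10E)-7,11,15-trimethylhexadeca-6,10,14-trien-2-ynoic acid, via dilithium but-2-ynoate dianion 3 (not isolated)
Conditions: LiN(i-Pr)2 (2.2 equiv), THF–DMPU, −78 °C; then 1, −78 → 0 °C; 1 M HCl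
Reagents that add atoms: none
Why: γ-Alkylation of a carboxylate-stabilised propargylic dianion (SN2 at the primary allylic bromide) joins C11 to C12 without touching the two E-olefins; no stereocenter is formed.

**Step 2**
Reactants: 4 (6E,10E)-7,11,15-trimethylhexadeca-6,10,14-trien-2-ynoic acid
Product: 6 16-norlabd-7-en-13-yn-15-oic acid (5α-H/9α-H/10β-CH3), via monocyclic ring A acid 5 (not isolated)
Conditions: (R)-2-hydroxy-2'-(2-fluorobenzyloxy)-1,1'-binaphthyl (2.2 equiv), SnCl4 (2.0 equiv), toluene, −78 °C, 3 d; then CF3CO2H (10 equiv), −78 °C, 1 d; Et3N, NaHCO3 (aq)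
Reagents that add atoms: none
Why: Yamamoto-type LBA (Lewis acid-assisted chiral Brønsted acid) polyene cyclization run as a Stork–Eschenmoser chair–chair cascade: enantioface-selective protonation of the terminal olefin by the (R)-ligand·SnCl4 acid (the antipode that turns homofarnesol into (−)-ambrox) closes ring A and fixes C5, the achiral CF3CO2H·SnCl4 then closes ring B by anti addition across the E-olefins (5α-H, 9α-H, 10β-CH3, trans-decalin), the electron-poor alkynoic acid cannot attack the C8 cation, and loss of H-7 should give mainly the 7-ene (8(17)- and 8-ene isomers are removed on AgNO3-silica).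

**Step 3**
Reactants: 6 16-norlabd-7-en-13-yn-15-oic acid
Product: 8 (13Z)-labda-7,13-dien-15-oic acid (5α-H/9α-H/10β-CH3), via C14 alkenylcopper carboxylate 7 (not isolated)
Conditions: MeLi (6 equiv), CuI (3 equiv), THF, −78 → −30 °C; NH4Cl (aq), then HCl to pH 3
Reagents that add atoms: lithium dimethylcuprate LiCuMe2, [Li+].C[Cu-]C
Why: Corey–Katzenellenbogen-type conjugate methylcupration of the alk-2-ynoic acid: methyl (at C13) and copper (at C14) add syn and protonation occurs with retention, so C12 ends cis to the carboxyl group, which is the 13Z geometry of the target.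

**Step 4**
Reactants: 8 (13Z)-labda-7,13-dien-15-oic acid
Product: 9 (13Z)-6-oxolabda-7,13-dien-15-oic acid
Conditions: CrO3, 3,5-dimethylpyrazole (15 equiv each), CH2Cl2, −20 °C
Reagents that add atoms: chromium trioxide CrO3, O=[Cr](=O)=O
Why: Allylic oxidation by the CrO3–3,5-dimethylpyrazole complex takes the only ring allylic methylene (C6) to the conjugated 7-en-6-one, the known outcome for drim-7-enes, while the electron-poor acrylic acid unit is not attacked; C5, C9 and C10 are untouched (the trans ring fusion is also the stable one next to the ketone).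

**Step 5**
Reactants: 9 (13Z)-6-oxolabda-7,13-dien-15-oic acid
Product: 10 (13Z)-6β-hydroxylabda-7,13-dien-15-oic acid
Conditions: NaBH4, CeCl3·7H2O, MeOH, −40 → 0 °C
Reagents that add atoms: none
Why: Luche 1,2-reduction: hydride can reach C6 only from the α-face because the β-face is blocked by the syn-axial C4β and C10β methyl groups, so the axial 6β-alcohol (C6 of the target) is formed.

**Step 6**
Reactants: 10 (13Z)-6β-hydroxylabda-7,13-dien-15-oic acid
Product: 12 (13Z)-6β-acetoxylabda-7,13-dien-15-oic acid, via acetic mixed anhydride 11 (not isolated)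
Conditions: Ac2O, Et3N, 4-(dimethylamino)pyridine (cat.), CH2Cl2, 23 °C; NaHCO3 (aq), then 1 M HCl
Reagents that add atoms: acetic anhydride, CC(=O)OC(C)=O
Why: 4-(Dimethylamino)pyridine-catalysed acetylation of the hindered allylic 6β-hydroxyl; the carboxyl group is acetylated at the same time to the mixed anhydride, which the bicarbonate work-up hydrolyses back to the acid; no stereocenter changes.

**Step 7**
Reactants: 12 (13Z)-6β-acetoxylabda-7,13-dien-15-oic acid
Product: 14 (13Z)-6β-acetoxy-7α-hydroxylabda-8,13-dien-15-oic acid, via 7α-hydroperoxide 13 (not isolated)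
Conditions: O2, tetraphenylporphyrin (cat.), visible light, CH2Cl2, 0 °C; then PPh3, 0 → 23 °C
Reagents that add atoms: dioxygen O2 (as singlet oxygen), O=O
Why: Schenck ene reaction: singlet oxygen bonds to C7 from the open α-face (the β-face carries the 6β-acetate and the C10 methyl) and removes the axial H-9α on the same face, so the olefin moves to C8=C9, C7 becomes 7α-OOH and the C9 stereocenter disappears; the conjugated acrylic acid olefin is inert and PPh3 reduces the O–O bond without touching C7.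

**Step 8**
Reactants: 14 (13Z)-6β-acetoxy-7α-hydroxylabda-8,13-dien-15-oic acid
Product: 16 (13Z)-6β-acetoxylabda-8,13-diene-7α,15-diol (the target), via isobutyl carbonic anhydride 15 (not isolated)
Conditions: i-BuOCOCl, N-methylmorpholine, THF, −15 °C; then NaBH4, THF–H2O, 0 °C
Reagents that add atoms: none
Why: Reduction of the acid via its isobutyl carbonic mixed anhydride with NaBH4 is selective for the activated carboxyl carbon, so the hindered 6β-acetate, the 7α-hydroxyl and the 13Z olefin survive and the C15 alcohol of the target results.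

**Compound list**
1 | (2E,6E)-farnesyl bromide, (2E,6E)-1-bromo-3,7,11-trimethyldodeca-2,6,10-triene | CC(C)=CCC/C(C)=C/CC/C(C)=C/CBr | starting material
2 | but-2-ynoic acid | CC#CC(=O)O | starting material
3 | dilithium but-2-ynoate dianion (lithium 4-lithiobut-2-ynoate) | [Li+].[Li+].[CH2-]C#CC(=O)[O-] | intermediate
4 | (6E,10E)-7,11,15-trimethylhexadeca-6,10,14-trien-2-ynoic acid | CC(C)=CCC/C(C)=C/CC/C(C)=C/CCC#CC(=O)O | intermediate
5 | (6E)-9-[(1S)-2,2-dimethyl-6-methylidenecyclohexyl]-7-methylnon-6-en-2-ynoic acid (monocyclic ring A acid, shown as the exocyclic olefin isomer) | C=C1CCCC(C)(C)[C@@H]1CC/C(C)=C/CCC#CC(=O)O | intermediate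
6 | 5-[(1S,4aS,8aS)-2,5,5,8a-tetramethyl-1,4,4a,5,6,7,8,8a-octahydronaphthalen-1-yl]pent-2-ynoic acid (16-norlabd-7-en-13-yn-15-oic acid; 5α-H, 9α-H, 10β-CH3) | C1C=C(C)[C@H](CCC#CC(=O)O)[C@@]2(C)CCCC(C)(C)[C@H]12 | intermediate
7 | lithium carboxylate of the C14 alkenylcopper adduct (methyl at C13 cis to copper, C12 cis to the carboxylate) | [Li+].C1C=C(C)[C@H](CC/C(C)=C(/[Cu])C(=O)[O-])[C@@]2(C)CCCC(C)(C)[C@H]12 | intermediate
8 | (2Z)-3-methyl-5-[(1S,4aS,8aS)-2,5,5,8a-tetramethyl-1,4,4a,5,6,7,8,8a-octahydronaphthalen-1-yl]pent-2-enoic acid ((13Z)-labda-7,13-dien-15-oic acid) | C1C=C(C)[C@H](CC/C(C)=C\C(=O)O)[C@@]2(C)CCCC(C)(C)[C@H]12 | intermediate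
9 | (13Z)-6-oxolabda-7,13-dien-15-oic acid (5α-H, 9α-H, 10β-CH3) | O=C1C=C(C)[C@H](CC/C(C)=C\C(=O)O)[C@@]2(C)CCCC(C)(C)[C@H]12 | intermediate
10 | (13Z)-6β-hydroxylabda-7,13-dien-15-oic acid (5α-H, 9α-H, 10β-CH3) | O[C@@H]1C=C(C)[C@H](CC/C(C)=C\C(=O)O)[C@@]2(C)CCCC(C)(C)[C@H]12 | intermediate
11 | acetic (13Z)-6β-acetoxylabda-7,13-dien-15-oic anhydride | CC(=O)O[C@@H]1C=C(C)[C@H](CC/C(C)=C\C(=O)OC(C)=O)[C@@]2(C)CCCC(C)(C)[C@H]12 | intermediate
12 | (13Z)-6β-acetoxylabda-7,13-dien-15-oic acid (5α-H, 9α-H, 10β-CH3) | CC(=O)O[C@@H]1C=C(C)[C@H](CC/C(C)=C\C(=O)O)[C@@]2(C)CCCC(C)(C)[C@H]12 | intermediate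
13 | (13Z)-6β-acetoxy-7α-hydroperoxylabda-8,13-dien-15-oic acid | CC(=O)O[C@@H]1[C@@H](OO)C(C)=C(CC/C(C)=C\C(=O)O)[C@@]2(C)CCCC(C)(C)[C@H]12 | intermediate
14 | (13Z)-6β-acetoxy-7α-hydroxylabda-8,13-dien-15-oic acid (5α-H, 10β-CH3) | CC(=O)O[C@@H]1[C@@H](O)C(C)=C(CC/C(C)=C\C(=O)O)[C@@]2(C)CCCC(C)(C)[C@H]12 | intermediate
15 | isobutyl carbonic (13Z)-6β-acetoxy-7α-hydroxylabda-8,13-dien-15-oic anhydride | CC(=O)O[C@@H]1[C@@H](O)C(C)=C(CC/C(C)=C\C(=O)OC(=O)OCC(C)C)[C@@]2(C)CCCC(C)(C)[C@H]12 | intermediate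
16 | (5S,6S,7S,10S,13Z)-6β-acetoxylabda-8,13-diene-7α,15-diol (CNP0183298.2) | CC(=O)O[C@@H]1[C@@H](O)C(C)=C(CC/C(C)=C\CO)[C@@]2(C)CCCC(C)(C)[C@H]12 | target

**Step count and weak points**
Total step count: 8. Longest linear sequence: 8 steps (1 → 16).

The three steps most likely to fail are steps 2, 7 and 1.

Step 2 (enantioselective bicyclization). The risks are incomplete closure of ring B, olefin isomers at C8 and modest ee with a free alkynoic acid. The fallback leaves the absolute configuration to a later kinetic resolution. It sets out from 4: SnCl4 and CF3CO2H alone (CH2Cl2, −78 °C) give racemic material, that is 6 together with its mirror image ent-6 F2. Methylcupration as in step 3 then passes through 7 and the mirror-image alkenylcopper carboxylate ent-7 F3 to 8 and ent-8 F4, and the chromium oxidation of step 4 gives 9 and ent-9 F5. Reduction with catecholborane and (S)-1-methyl-3,3-diphenyltetrahydro-1H,3H-pyrrolo[1,2-c][1,3,2]oxazaborole (toluene, −78 °C) should consume only 9, because its open α-face is the face this catalyst prefers when C5 is the large and C7 the small carbonyl substituent. The route is rejoined at 10, while ent-9 F5 stays behind as ketone and is removed by chromatography (at most half of the material is used).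

Step 7 (ene reaction). The risks are a slow reaction of the acetoxy-deactivated olefin and abstraction of a C17 hydrogen, which would give the exocyclic 8(17)-ene. The fallback brings the oxygen in at C9 and transposes it. It sets out from 9: the potassium dienolate (KOt-Bu, t-BuOH–THF, 0 °C) is oxygenated by O2 at the γ-carbon from the α-face to (13Z)-9α-hydroperoxy-6-oxolabda-7,13-dien-15-oic acid F6, which P(OEt)3 in the same flask reduces to (13Z)-9α-hydroxy-6-oxolabda-7,13-dien-15-oic acid F7. Luche reduction gives (13Z)-6β,9α-dihydroxylabda-7,13-dien-15-oic acid F8. Acetylation as in step 6 touches only the secondary 6β-hydroxyl and gives, through its acetic mixed anhydride F9, (13Z)-6β-acetoxy-9α-hydroxylabda-7,13-dien-15-oic acid F10. A catalytic amount of Ph3SiOReO3 (Et2O, 0 °C) then shifts the tertiary allylic hydroxyl suprafacially from C9α to C7α while the olefin moves to the tetrasubstituted C8=C9 position, which rejoins the route at 14.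

Step 1 (dianion alkylation). The risks are α-alkylation to an allenic acid and SN2' attack on the allylic bromide. The fallback builds the alkynoic acid from a propargyl anion equivalent. It sets out from 1: 3-lithio-1-(trimethylsilyl)propyne (from 1-(trimethylsilyl)propyne and n-BuLi, THF, −78 °C) gives trimethyl[(5E,9E)-6,10,14-trimethylpentadeca-5,9,13-trien-1-yn-1-yl]silane F1. Fluoride-induced desilylative carboxylation (CsF, CO2, DMSO, 23 °C; HCl work-up) returns to the route at 4.

**Further compounds**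
F1 | step 1 | trimethyl[(5E,9E)-6,10,14-trimethylpentadeca-5,9,13-trien-1-yn-1-yl]silane | CC(C)=CCC/C(C)=C/CC/C(C)=C/CCC#C[Si](C)(C)C
F2 | step 2 | ent-6, 5-[(1R,4aR,8aR)-2,5,5,8a-tetramethyl-1,4,4a,5,6,7,8,8a-octahydronaphthalen-1-yl]pent-2-ynoic acid | C1C=C(C)[C@@H](CCC#CC(=O)O)[C@]2(C)CCCC(C)(C)[C@@H]12
F3 | step 2 | ent-7, mirror image of the C14 alkenylcopper lithium carboxylate | [Li+].C1C=C(C)[C@@H](CC/C(C)=C(/[Cu])C(=O)[O-])[C@]2(C)CCCC(C)(C)[C@@H]12
F4 | step 2 | ent-8, (2Z)-3-methyl-5-[(1R,4aR,8aR)-2,5,5,8a-tetramethyl-1,4,4a,5,6,7,8,8a-octahydronaphthalen-1-yl]pent-2-enoic acid | C1C=C(C)[C@@H](CC/C(C)=C\C(=O)O)[C@]2(C)CCCC(C)(C)[C@@H]12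
F5 | step 2 | ent-9, mirror image of (13Z)-6-oxolabda-7,13-dien-15-oic acid | O=C1C=C(C)[C@@H](CC/C(C)=C\C(=O)O)[C@]2(C)CCCC(C)(C)[C@@H]12
F6 | step 7 | (13Z)-9α-hydroperoxy-6-oxolabda-7,13-dien-15-oic acid | O=C1C=C(C)[C@](OO)(CC/C(C)=C\C(=O)O)[C@@]2(C)CCCC(C)(C)[C@H]12
F7 | step 7 | (13Z)-9α-hydroxy-6-oxolabda-7,13-dien-15-oic acid | O=C1C=C(C)[C@](O)(CC/C(C)=C\C(=O)O)[C@@]2(C)CCCC(C)(C)[C@H]12
F8 | step 7 | (13Z)-6β,9α-dihydroxylabda-7,13-dien-15-oic acid | O[C@@H]1C=C(C)[C@](O)(CC/C(C)=C\C(=O)O)[C@@]2(C)CCCC(C)(C)[C@H]12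
F9 | step 7 | acetic (13Z)-6β-acetoxy-9α-hydroxylabda-7,13-dien-15-oic anhydride | CC(=O)O[C@@H]1C=C(C)[C@](O)(CC/C(C)=C\C(=O)OC(C)=O)[C@@]2(C)CCCC(C)(C)[C@H]12
F10 | step 7 | (13Z)-6β-acetoxy-9α-hydroxylabda-7,13-dien-15-oic acid | CC(=O)O[C@@H]1C=C(C)[C@](O)(CC/C(C)=C\C(=O)O)[C@@]2(C)CCCC(C)(C)[C@H]12
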